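**Plan**
- Retrosynthesis: the silyl and MOM ethers are removed first; ring A is then cut at C7–C7a, C6–C7, C4–C5 and C3a–C4, giving furyl diazo ketone 19 and siloxyalkyne 20. Further cuts are the C–N2 bond, the furan C5–aryl bond, the furan C2–acyl bond, the two aryl–prenyl bonds and the C3–isopropenyl bond of the side-chain acid.
- Enabling feature: ring A (C3a, C4, C5, C6, C7, C7a) is a resorcinol ring with O at C4 and C6, H at C5 and the alkyl group at C7, fused through C3a–C7a to a furan whose C2=C3 bond can act as the third π bond of a dienylketene.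
- Forward: ring B is made from 5-bromoresorcinol (MOM protection, diiodination, two I/Mg exchange–prenylations). The chiral 5-bromo-2-furyl ketone is made separately, and the two are joined by Negishi coupling. Diazo transfer follows, ring A is built last on the furan, and the phenols are unmasked in two steps.
- Stereochemistry: the single centre is set by Rh/(R)-BINAP conjugate addition of isopropenyl to the si face of C3 of ethyl crotonate and is carried unchanged. The descriptor switches from S (10–18) to R (19–27) only because the neighbouring carbon gains CIP priority.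

Key step: step 10

Assumption: triisopropylsiloxyacetylene 20, a known ynol silyl ether obtainable by O-silylation of the corresponding lithium ynolate, is taken as a purchasable or stock reagent.

Abbreviation in names: Ar = 3,5-bis(methoxymethoxy)-2,6-bis(3-methylbut-2-en-1-yl)phenyl.

**Route**

Step 1
Reactants: 1 5-bromoresorcinol
Product: 2 1-bromo-3,5-bis(methoxymethoxy)benzene
Conditions: NaH (2.5 equiv), MOMCl (2.5 equiv), DMF, 0 °C → rt
Reagents that add atoms: chloromethyl methyl ether, COCCl
Why: Williamson O-alkylation of the bis-phenoxide should give the bis-MOM ether, which tolerates the later organometallic steps and keeps the ring activated for iodination.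

Step 2
Reactants: 2 1-bromo-3,5-bis(methoxymethoxy)benzene
Product: 3 3-bromo-2,4-diiodo-1,5-bis(methoxymethoxy)benzene
Conditions: NIS (2.4 equiv), MeCN, 0 °C → rt, dark (TFA 5 mol% if the second iodination stalls)
Reagents that add atoms: N-iodosuccinimide, O=C1CCC(=O)N1I
Why: Electrophilic aromatic iodination of a resorcinol diether is expected at the two carbons that are ortho to one ether and para to the other (here the carbons flanking C–Br) in preference to the doubly ortho carbon between the ethers.

Step 3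
Reactants: 3 3-bromo-2,4-diiodo-1,5-bis(methoxymethoxy)benzene
Product: 5 3-bromo-2-iodo-1,5-bis(methoxymethoxy)-4-(3-methylbut-2-en-1-yl)benzene, via arylmagnesium chloride 4 (not isolated)
Conditions: i-PrMgCl·LiCl (1.05 equiv), THF, –40 °C; CuBr·SMe2 (10 mol%), prenyl bromide (1.3 equiv), –40 → 0 °C
Reagents that add atoms: 1-bromo-3-methylbut-2-ene (prenyl bromide), CC(C)=CCBr
Why: Knochel iodine–magnesium exchange (iodine before bromine, helped by the ortho OMOM group, and only once because the aryl-Mg product is electron-rich) followed by copper-catalysed allylic substitution, in which the di-ortho-substituted aryl copper should attack the unhindered CH2 terminus of prenyl bromide (SN2).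

Step 4
Reactants: 5 3-bromo-2-iodo-1,5-bis(methoxymethoxy)-4-(3-methylbut-2-en-1-yl)benzene
Product: 7 3-bromo-1,5-bis(methoxymethoxy)-2,4-bis(3-methylbut-2-en-1-yl)benzene, via arylmagnesium chloride 6 (not isolated)
Conditions: i-PrMgCl·LiCl (1.05 equiv), THF, –40 °C; CuBr·SMe2 (10 mol%), prenyl bromide (1.3 equiv), –40 → 0 °C
Reagents that add atoms: 1-bromo-3-methylbut-2-ene (prenyl bromide), CC(C)=CCBr
Why: The same iodine–magnesium exchange and copper-catalysed SN2 prenylation is repeated on the remaining C–I bond, leaving the C–Br bond for the later coupling.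

Step 5
Reactants: 8 ethyl (E)-but-2-enoate (ethyl crotonate); 9 isopropenylboronic acid pinacol ester
Product: 10 ethyl (3S)-3,4-dimethylpent-4-enoate
Conditions: [Rh(cod)OH]2 (2.5 mol%), (R)-BINAP (6 mol%), KOH (10 mol%), 9 (2 equiv), dioxane/H2O 10:1, 50 °C
Reagents that add atoms: none
Why: Hayashi–Miyaura rhodium-catalysed asymmetric 1,4-addition, in which the isopropenyl–Rh(BINAP) species inserts the (E)-enoate and (R)-BINAP, by the accepted quadrant model for (E)-enoates, steers the alkenyl group to the si face of C3 to set the (S) centre (the rotation of the derived acid is to be compared with the known (S)-acid before the material is carried on).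

Step 6
Reactants: 10 ethyl (3S)-3,4-dimethylpent-4-enoate
Product: 11 (3S)-N-methoxy-N,3,4-trimethylpent-4-enamide
Conditions: MeNHOMe·HCl (1.5 equiv), i-PrMgCl (3.0 equiv), THF, –20 → 0 °C
Reagents that add atoms: N,O-dimethylhydroxylamine hydrochloride, CNOC.Cl
Why: Direct aminolysis of the ester by the chloromagnesium amide gives the Weinreb amide without touching the β stereocentre, which carries no acidic hydrogen.

Step 7
Reactants: 12 2,5-dibromofuran; 11 (3S)-N-methoxy-N,3,4-trimethylpent-4-enamide
Product: 14 (3S)-1-(5-bromofuran-2-yl)-3,4-dimethylpent-4-en-1-one, via 5-bromo-2-furyllithium 13 (not isolated)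
Conditions: 12 (1.2 equiv), n-BuLi (1.15 equiv), THF, –78 °C, 20 min; 11, –78 → –20 °C; aq. NH4Cl
Reagents that add atoms: none
Why: Selective mono bromine–lithium exchange of the dibromofuran followed by Weinreb ketone synthesis, where the chelated tetrahedral adduct prevents over-addition and the remaining C–Br bond is kept as the coupling handle.

Step 8
Reactants: 7 3-bromo-1,5-bis(methoxymethoxy)-2,4-bis(3-methylbut-2-en-1-yl)benzene; 14 (3S)-1-(5-bromofuran-2-yl)-3,4-dimethylpent-4-en-1-one
Product: 17 (3S)-1-{5-[Ar]furan-2-yl}-3,4-dimethylpent-4-en-1-one, via aryllithium 15 (not isolated), via arylzinc chloride 16 (not isolated)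
Conditions: 7 (1.3 equiv), n-BuLi (1.3 equiv), THF, –78 °C; ZnCl2 (1.4 equiv), –78 °C → rt; 14, Pd(OAc)2 (2 mol%), SPhos (4 mol%), THF, 50 °C
Reagents that add atoms: none
Why: Negishi coupling: the arylzinc is too weakly basic to enolise the ketone, the 2-acyl-5-bromofuran is activated for oxidative addition, and the biaryl phosphine ligand copes with the di-ortho-substituted aryl partner.

Step 9
Reactants: 17 (3S)-1-{5-[Ar]furan-2-yl}-3,4-dimethylpent-4-en-1-one
Product: 19 (3R)-2-diazo-1-{5-[Ar]furan-2-yl}-3,4-dimethylpent-4-en-1-one, via α-trifluoroacetyl ketone 18 (not isolated)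
Conditions: LiHMDS (1.1 equiv), THF, –78 °C; CF3CO2CH2CF3 (1.2 equiv), –78 °C; brief cold 1 M HCl wash; p-ABSA (1.5 equiv), Et3N (1.5 equiv), H2O (1 equiv), MeCN, rt
Reagents that add atoms: 4-acetamidobenzenesulfonyl azide, CC(=O)Nc1ccc(cc1)S(=O)(=O)N=[N+]=[N-]; 2,2,2-trifluoroethyl trifluoroacetate, O=C(OCC(F)(F)F)C(F)(F)F (its CF3CO group is held only in 18)
Why: Detrifluoroacetylative (deacylative Regitz-type) diazo transfer: the only enolisable position is trifluoroacetylated, and the activated diketone takes up the diazo group with loss of the trifluoroacetyl group as the N-acylsulfonamide, while the adjacent stereocentre is never deprotonated.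

Step 10
Reactants: 19 (3R)-2-diazo-1-{5-[Ar]furan-2-yl}-3,4-dimethylpent-4-en-1-one; 20 triisopropylsiloxyacetylene
Product: 25 2-[Ar]-7-[(2R)-3-methylbut-3-en-2-yl]-6-[(triisopropylsilyl)oxy]-1-benzofuran-4-ol, via furyl(alkyl)ketene 21 (not isolated), via 4-furylcyclobutenone 22 (not isolated), via dienylketene 23 (not isolated), via 3aH-benzofuran-4-one 24 (not isolated)
Conditions: 20 (2 equiv), degassed ClCH2CH2Cl (0.05 M), hν (300–365 nm, Pyrex), rt; then 80 °C
Reagents that add atoms: none
Why: Irradiation expels N2 from 19 and the furyl group migrates from the carbonyl carbon to the diazo carbon (Wolff rearrangement, forming C7–C7a) to give ketene 21, to which the electron-rich siloxyalkyne adds in a polarity-matched [2+2] cycloaddition, its CH carbon bonding to the ketene carbonyl carbon (C4–C5) and its oxygen-bearing carbon to the ketene α-carbon (C6–C7), giving cyclobutenone 22. Heating opens 22 by 4π electrocyclisation to dienylketene 23, whose third π bond is the furan C2=C3 bond, and ring A is closed by a thermal disrotatory 6π electrocyclisation (ketene carbon to furan C3, forming C3a–C4) to dienone 24, which tautomerises to phenol 25. This is the photochemical Wolff variant of the Danheiser benzannulation, a reaction type established for furyl and other heteroaryl diazo ketones with siloxyacetylenes. No stereocentre is created, and the side-chain centre stays attached to sp2 carbons and carries no acidic hydrogen, so it should pass through unchanged. The step needs furyl migration to outrun the 1,2-hydride shift from the neighbouring methine, which metal-free photolysis favours, and it needs a single regiochemistry in the [2+2] step, which the polarisation of the siloxyalkyne secures. The ring opening of 22 that puts the alkyl group instead of the furan next to the ketene is reversible and should drain into 25, and closure can only reach furan C3, so the pattern O (C4), H (C5), O (C6), alkyl (C7) is fixed by connectivity.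

Step 11
Reactants: 25 2-[Ar]-7-[(2R)-3-methylbut-3-en-2-yl]-6-[(triisopropylsilyl)oxy]-1-benzofuran-4-ol
Product: 26 5-{4-hydroxy-7-[(2R)-3-methylbut-3-en-2-yl]-6-[(triisopropylsilyl)oxy]-1-benzofuran-2-yl}-4,6-bis(3-methylbut-2-en-1-yl)benzene-1,3-diol
Conditions: TMSOTf (6 equiv), 2,2'-bipyridyl (9 equiv), MeCN, 0 °C → rt; then H2O, rt
Reagents that add atoms: none
Why: The TMSOTf–2,2'-bipyridyl cleavage of aryl MOM ethers runs through aryl TMS ethers that water hydrolyses, with the methoxymethyl fragment trapped on the pyridine base, so no protic acid or free oxocarbenium ion is present to cyclise the ortho-prenyl phenols, add to the isopropenyl group or alkylate the electron-rich rings, and the C6 silyl ether stays in place.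

Step 12
Reactants: 26 5-{4-hydroxy-7-[(2R)-3-methylbut-3-en-2-yl]-6-[(triisopropylsilyl)oxy]-1-benzofuran-2-yl}-4,6-bis(3-methylbut-2-en-1-yl)benzene-1,3-diol
Product: 27 5-{4,6-dihydroxy-7-[(2R)-3-methylbut-3-en-2-yl]-1-benzofuran-2-yl}-4,6-bis(3-methylbut-2-en-1-yl)benzene-1,3-diol (CNP0208883.1)
Conditions: TBAF (1.2 equiv), AcOH (1.2 equiv), THF, 0 °C, under Ar
Reagents that add atoms: none
Why: Fluoride-driven cleavage of the aryl silyl ether under acetic acid buffering should free the last phenol without touching the prenyl or isopropenyl groups or the (R) centre.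

**Compound list**

1 | 5-bromoresorcinol | Oc1cc(O)cc(Br)c1 | starting material
2 | 1-bromo-3,5-bis(methoxymethoxy)benzene | COCOc1cc(OCOC)cc(Br)c1 | intermediate
3 | 3-bromo-2,4-diiodo-1,5-bis(methoxymethoxy)benzene | COCOc1cc(OCOC)c(I)c(Br)c1I | intermediate
4 | [2-bromo-3-iodo-4,6-bis(methoxymethoxy)phenyl]magnesium chloride | COCOc1cc(OCOC)c(I)c(Br)c1[Mg]Cl | intermediate
5 | 3-bromo-2-iodo-1,5-bis(methoxymethoxy)-4-(3-methylbut-2-en-1-yl)benzene | COCOc1cc(OCOC)c(I)c(Br)c1CC=C(C)C | intermediate
6 | [2-bromo-4,6-bis(methoxymethoxy)-3-(3-methylbut-2-en-1-yl)phenyl]magnesium chloride | COCOc1cc(OCOC)c(CC=C(C)C)c(Br)c1[Mg]Cl | intermediate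
7 | 3-bromo-1,5-bis(methoxymethoxy)-2,4-bis(3-methylbut-2-en-1-yl)benzene | COCOc1cc(OCOC)c(CC=C(C)C)c(Br)c1CC=C(C)C | intermediate
8 | ethyl (E)-but-2-enoate | C/C=C/C(=O)OCC | starting material
9 | isopropenylboronic acid pinacol ester | C=C(C)B1OC(C)(C)C(C)(C)O1 | starting material
10 | ethyl (3S)-3,4-dimethylpent-4-enoate | C=C(C)[C@@H](C)CC(=O)OCC | intermediate
11 | (3S)-N-methoxy-N,3,4-trimethylpent-4-enamide | C=C(C)[C@@H](C)CC(=O)N(C)OC | intermediate
12 | 2,5-dibromofuran | Brc1ccc(Br)o1 | starting material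
13 | (5-bromofuran-2-yl)lithium | [Li]c1ccc(Br)o1 | intermediate
14 | (3S)-1-(5-bromofuran-2-yl)-3,4-dimethylpent-4-en-1-one | C=C(C)[C@@H](C)CC(=O)c1ccc(Br)o1 | intermediate
15 | [3,5-bis(methoxymethoxy)-2,6-bis(3-methylbut-2-en-1-yl)phenyl]lithium | COCOc1cc(OCOC)c(CC=C(C)C)c([Li])c1CC=C(C)C | intermediate
16 | [3,5-bis(methoxymethoxy)-2,6-bis(3-methylbut-2-en-1-yl)phenyl]zinc chloride | COCOc1cc(OCOC)c(CC=C(C)C)c([Zn]Cl)c1CC=C(C)C | intermediate
17 | (3S)-1-{5-[3,5-bis(methoxymethoxy)-2,6-bis(3-methylbut-2-en-1-yl)phenyl]furan-2-yl}-3,4-dimethylpent-4-en-1-one | C=C(C)[C@@H](C)CC(=O)c1ccc(-c2c(CC=C(C)C)c(OCOC)cc(OCOC)c2CC=C(C)C)o1 | intermediate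
18 | 1-{5-[Ar]furan-2-yl}-4,4,4-trifluoro-2-[(2S)-3-methylbut-3-en-2-yl]butane-1,3-dione (C2 epimers and enol) | C=C(C)[C@@H](C)C(C(=O)C(F)(F)F)C(=O)c1ccc(-c2c(CC=C(C)C)c(OCOC)cc(OCOC)c2CC=C(C)C)o1 | intermediate
19 | (3R)-2-diazo-1-{5-[Ar]furan-2-yl}-3,4-dimethylpent-4-en-1-one | C=C(C)[C@@H](C)C(=[N+]=[N-])C(=O)c1ccc(-c2c(CC=C(C)C)c(OCOC)cc(OCOC)c2CC=C(C)C)o1 | intermediate
20 | triisopropylsiloxyacetylene | C#CO[Si](C(C)C)(C(C)C)C(C)C | starting material
21 | (3R)-2-{5-[Ar]furan-2-yl}-3,4-dimethylpenta-1,4-dien-1-one (ketene) | C=C(C)[C@@H](C)C(=C=O)c1ccc(-c2c(CC=C(C)C)c(OCOC)cc(OCOC)c2CC=C(C)C)o1 | intermediate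
22 | 4-{5-[Ar]furan-2-yl}-4-[(2R)-3-methylbut-3-en-2-yl]-3-[(triisopropylsilyl)oxy]cyclobut-2-en-1-one (both C4 epimers) | C=C(C)[C@@H](C)C1(c2ccc(-c3c(CC=C(C)C)c(OCOC)cc(OCOC)c3CC=C(C)C)o2)C(=O)C=C1O[Si](C(C)C)(C(C)C)C(C)C | intermediate
23 | (3E,5R)-4-{5-[Ar]furan-2-yl}-5,6-dimethyl-3-[(triisopropylsilyl)oxy]hepta-1,3,6-trien-1-one (dienylketene) | C=C(C)[C@@H](C)/C(c1ccc(-c2c(CC=C(C)C)c(OCOC)cc(OCOC)c2CC=C(C)C)o1)=C(\O[Si](C(C)C)(C(C)C)C(C)C)C=C=O | intermediate
24 | 2-[Ar]-7-[(2R)-3-methylbut-3-en-2-yl]-6-[(triisopropylsilyl)oxy]-1-benzofuran-4(3aH)-one (C3a epimers) | C=C(C)[C@@H](C)C1=C2OC(-c3c(CC=C(C)C)c(OCOC)cc(OCOC)c3CC=C(C)C)=CC2C(=O)C=C1O[Si](C(C)C)(C(C)C)C(C)C | intermediate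
25 | 2-[3,5-bis(methoxymethoxy)-2,6-bis(3-methylbut-2-en-1-yl)phenyl]-7-[(2R)-3-methylbut-3-en-2-yl]-6-[(triisopropylsilyl)oxy]-1-benzofuran-4-ol | C=C(C)[C@@H](C)c1c(O[Si](C(C)C)(C(C)C)C(C)C)cc(O)c2cc(-c3c(CC=C(C)C)c(OCOC)cc(OCOC)c3CC=C(C)C)oc12 | intermediate
26 | 5-{4-hydroxy-7-[(2R)-3-methylbut-3-en-2-yl]-6-[(triisopropylsilyl)oxy]-1-benzofuran-2-yl}-4,6-bis(3-methylbut-2-en-1-yl)benzene-1,3-diol | C=C(C)[C@@H](C)c1c(O[Si](C(C)C)(C(C)C)C(C)C)cc(O)c2cc(-c3c(CC=C(C)C)c(O)cc(O)c3CC=C(C)C)oc12 | intermediate
27 | 5-{4,6-dihydroxy-7-[(2R)-3-methylbut-3-en-2-yl]-1-benzofuran-2-yl}-4,6-bis(3-methylbut-2-en-1-yl)benzene-1,3-diol (CNP0208883.1) | C=C(C)[C@@H](C)c1c(O)cc(O)c2cc(-c3c(CC=C(C)C)c(O)cc(O)c3CC=C(C)C)oc12 | target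

**Count**

Total steps: 12. Longest linear sequence: 9 steps (1, 2, 3, 4, 8, 9, 10, 11, 12 from 5-bromoresorcinol); the side-chain branch (5, 6, 7) joins at step 8.

**Steps most likely to fail**

1. Step 10. After loss of nitrogen the acyl carbene (or the excited diazo ketone) may shift the neighbouring methine hydrogen instead of the furyl group, which would give a conjugated enone and erase the stereocentre. The dienylketene isomer with the alkyl group next to the ketene may also leak away by 1,5-hydrogen shift, and the arylbenzofuran may be photolysed further. The fallback reaches ketene 21 without a carbene and without light. Arylzinc chloride 16 is coupled with an excess of 2,5-dibromofuran 12 (Pd(OAc)2/SPhos, THF) to give 2-bromo-5-[Ar]furan F1. The lithium enolate of ester 10 is then α-arylated with F1 (LiHMDS, Pd(dba)2/P(t-Bu)3, toluene, rt) to give ethyl (3S)-2-{5-[Ar]furan-2-yl}-3,4-dimethylpent-4-enoate F2, whose C2 epimers are of no consequence because C2 becomes the ketene carbon. Saponification (LiOH, THF/H2O) gives (3S)-2-{5-[Ar]furan-2-yl}-3,4-dimethylpent-4-enoic acid F3. 1-Chloro-N,N,2-trimethylpropenylamine (CH2Cl2, 0 °C) converts it under neutral conditions into the acid chloride (3S)-2-{5-[Ar]furan-2-yl}-3,4-dimethylpent-4-enoyl chloride F4. Slow addition of Et3N to F4 and 20 in toluene at 80 °C releases 21 by dehydrochlorination, and 21 then runs thermally through 22, 23 and 24. This fallback sets out from 10 and 16 and returns to the route at 25.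

2. Step 5. Transmetalation of the pinacol boronate and insertion of the weakly electrophilic crotonate may be slow enough for protodeboronation to win, and face discrimination with the small isopropenyl group may be incomplete. The fallback is an auxiliary-controlled cuprate addition. Ester 8 is saponified to (E)-but-2-enoic acid F5 (which can also be bought), activated with PivCl/Et3N as but-2-enoic pivalic anhydride F6, and acylated onto lithiated (R)-4-phenyl-1,3-oxazolidin-2-one to give (4R)-3-[(2E)-but-2-enoyl]-4-phenyl-1,3-oxazolidin-2-one F7. Isopropenylmagnesium bromide/CuBr·SMe2 (THF/Me2S, –78 → –20 °C) should add to the magnesium-chelated syn-s-cis imide from the face opposite the phenyl group, the si face of C3, to give (4R)-3-[(3S)-3,4-dimethylpent-4-enoyl]-4-phenyl-1,3-oxazolidin-2-one F8. MeNHOMe·HCl/AlMe3 (CH2Cl2, 0 °C) then transamidates F8 with release of the auxiliary. This fallback sets out from 8 and returns to the route at 11.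

3. Step 2. The second iodination may drift to the carbon between the two ether groups or stall for steric reasons beside bromine, and acid formed on the way may erode the MOM ethers. The fallback places both prenyl groups by aromatic Claisen rearrangement. Diol 1 is O-alkylated with 3-chloro-3-methylbut-1-yne (DBU, CuCl2 cat., MeCN, 0 °C) to give 1-bromo-3,5-bis[(2-methylbut-3-yn-2-yl)oxy]benzene F9. Lindlar semihydrogenation gives 1-bromo-3,5-bis[(2-methylbut-3-en-2-yl)oxy]benzene F10. Heating (PhNEt2, 130–150 °C) should bring about two [3,3] shifts, each to the ortho carbon next to bromine: that carbon is para to the other oxygen and adjacent to the meta halogen, and both effects favour it over the carbon between the oxygens. The product is 5-bromo-4,6-bis(3-methylbut-2-en-1-yl)benzene-1,3-diol F11, which NaH/MOMCl protects as in step 1. This fallback sets out from 1 and returns to the route at 7.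

**Further compounds**

F1 | step 10 | 2-bromo-5-[3,5-bis(methoxymethoxy)-2,6-bis(3-methylbut-2-en-1-yl)phenyl]furan | Brc1ccc(-c2c(CC=C(C)C)c(OCOC)cc(OCOC)c2CC=C(C)C)o1
F2 | step 10 | ethyl (3S)-2-{5-[Ar]furan-2-yl}-3,4-dimethylpent-4-enoate (C2 epimers) | C=C(C)[C@@H](C)C(C(=O)OCC)c1ccc(-c2c(CC=C(C)C)c(OCOC)cc(OCOC)c2CC=C(C)C)o1
F3 | step 10 | (3S)-2-{5-[Ar]furan-2-yl}-3,4-dimethylpent-4-enoic acid (C2 epimers) | C=C(C)[C@@H](C)C(C(=O)O)c1ccc(-c2c(CC=C(C)C)c(OCOC)cc(OCOC)c2CC=C(C)C)o1
F4 | step 10 | (3S)-2-{5-[Ar]furan-2-yl}-3,4-dimethylpent-4-enoyl chloride (C2 epimers) | C=C(C)[C@@H](C)C(C(=O)Cl)c1ccc(-c2c(CC=C(C)C)c(OCOC)cc(OCOC)c2CC=C(C)C)o1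
F5 | step 5 | (E)-but-2-enoic acid | C/C=C/C(=O)O
F6 | step 5 | (E)-but-2-enoic pivalic anhydride | C/C=C/C(=O)OC(=O)C(C)(C)C
F7 | step 5 | (4R)-3-[(2E)-but-2-enoyl]-4-phenyl-1,3-oxazolidin-2-one | C/C=C/C(=O)N1C(=O)OC[C@H]1c1ccccc1
F8 | step 5 | (4R)-3-[(3S)-3,4-dimethylpent-4-enoyl]-4-phenyl-1,3-oxazolidin-2-one | C=C(C)[C@@H](C)CC(=O)N1C(=O)OC[C@H]1c1ccccc1
F9 | step 2 | 1-bromo-3,5-bis[(2-methylbut-3-yn-2-yl)oxy]benzene | C#CC(C)(C)Oc1cc(OC(C)(C)C#C)cc(Br)c1
F10 | step 2 | 1-bromo-3,5-bis[(2-methylbut-3-en-2-yl)oxy]benzene | C=CC(C)(C)Oc1cc(OC(C)(C)C=C)cc(Br)c1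
F11 | step 2 | 5-bromo-4,6-bis(3-methylbut-2-en-1-yl)benzene-1,3-diol | Oc1cc(O)c(CC=C(C)C)c(Br)c1CC=C(C)C
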